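**Retrosynthetic overview**
1. Acid 14 ⇐ methyl ester 13 ⇐ (C2–C3 bond) cyclic peroxycarbenium ion from dioxolanol 10 plus an acetate silyl ketene acetal. This step is catalyst-controlled and sets C3.
2. 10 ⇐ H2O2 plus (E)-enone 8. Enantioselective conjugate hydroperoxidation makes C5–O and sets C5, and peroxyhemiketalisation then makes C3–O. This is the key step.
3. 8 ⇐ terminal alkyne 6 by syn-methylalumination/acylation. This fixes the E-trisubstituted alkene that encodes C5.
4. 6 ⇐ (C10–C11, sp2–sp2) deca-1,9-diyne 4 plus dienyl iodide 3 by hydrozirconation/Negishi coupling. 3 ⇐ leaf alcohol 1.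
5. Ring order: there is one ring only, the 1,2-dioxolane, closed in step 5 once the whole C20 chain is in place.

Assumption: the absolute sense of induction of the chiral catalysts in steps 5 and 6 is extrapolated from simpler substrates. Both catalysts exist in both (pseudo)enantiomeric forms, and the form that gives the drawn configuration is the one meant.

**Step 1**
Reactants: 1 (Z)-hex-3-en-1-ol
Product: 2 (Z)-hex-3-enal
Conditions: DMP (1.1 equiv), CH2Cl2, 0 °C → rt, 1 h; short silica plug, used at once
Reagents that add atoms: none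
Why: Dess–Martin oxidation is fast and essentially neutral, so the β,γ-Z-alkene neither migrates into conjugation nor isomerises if the aldehyde is used directly.

**Step 2**
Reactants: 2 (Z)-hex-3-enal
Product: 3 (1E,4Z)-1-iodohepta-1,4-diene
Conditions: CrCl2 (6 equiv), CHI3 (2 equiv), dioxane/THF 6:1, 0 °C → rt
Reagents that add atoms: iodoform, C(I)(I)I
Why: In the Takai olefination the gem-dichromium species adds to the aldehyde and eliminates to the E-vinyl iodide (about 8–10:1 in dioxane-rich solvent) under non-basic conditions that leave the skipped Z-alkene in place; the minor isomer is removed on AgNO3-silica at 6 or 8.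

**Step 3**
Reactants: 3 (1E,4Z)-1-iodohepta-1,4-diene; 4 deca-1,9-diyne
Product: 6 (9E,11E,14Z)-heptadeca-9,11,14-trien-1-yne, via alkenylzirconocene chloride 5 (not isolated)
Conditions: 4 (3 equiv), Cp2Zr(H)Cl (1.1 equiv), THF, rt, 30 min; then 3 (1.0 equiv), Pd(PPh3)4 (5 mol %), rt; excess 4 recovered by distillation
Reagents that add atoms: none
Why: Syn, anti-Markovnikov hydrozirconation followed by Negishi alkenyl–alkenyl coupling proceeds with retention on both partners and gives the E,E-diene; the excess of the symmetric diyne holds double reaction below about 10 %, and that by-product has no alkyne, so it drops out after step 4.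

**Step 4**
Reactants: 6 (9E,11E,14Z)-heptadeca-9,11,14-trien-1-yne
Product: 8 (3E,11E,13E,16Z)-4-methylnonadeca-3,11,13,16-tetraen-2-one, via dimethyl(alkenyl)alane 7 (not isolated)
Conditions: Me3Al (2 equiv), Cp2ZrCl2 (0.25 equiv), CH2Cl2, 0 °C → rt; volatiles removed in vacuo; AcCl (1.5 equiv), Pd(PPh3)4 (5 mol %), THF, 0 °C
Reagents that add atoms: trimethylaluminium, C[Al](C)C; acetyl chloride, CC(=O)Cl
Why: Negishi Zr-catalysed methylalumination adds Me and Al syn, with Me on the internal carbon, only to the terminal alkyne (internal alkenes are inert), and Pd-catalysed acylation of the alkenylalane occurs with retention, giving the E-enone with >98 % geometric purity.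

**Step 5**
Reactants: 8 (3E,11E,13E,16Z)-4-methylnonadeca-3,11,13,16-tetraen-2-one
Product: 10 (5S)-3,5-dimethyl-5-[(7E,9E,12Z)-pentadeca-7,9,12-trien-1-yl]-1,2-dioxolan-3-ol, via hydroperoxy ketone 9 (not isolated)
Conditions: 9-amino-9-deoxy-epi-quinidine (20 mol %), Cl3CCO2H (40 mol %), 50 % aq H2O2 (5 equiv), dioxane, 25 °C, 48–72 h, Ar, dark, trace BHT
Reagents that add atoms: hydrogen peroxide, OO
Why: Proposed new method: enantioselective conjugate hydroperoxidation of an acyclic β,β-dialkyl enone, creating a tetrasubstituted C–OO stereocentre. The small primary amine condenses with the methyl ketone to an iminium ion, and the protonated quinuclidine binds H2O2 and delivers it to the Si face of C4, so the fixed E geometry turns the methyl/chain difference into 5S. Hydrolysis gives 9, whose 5-exo closure onto the ketone (helped by the gem-dialkyl effect) forms the second ring C–O bond and takes the adduct out of the retro-Michael and epoxide-forming pathways. H2O2 acts here as a nucleophile, so the electron-rich triene is not touched, and the C3 anomer mixture is irrelevant. The closest known reaction types are cinchona primary-amine-salt hydroperoxidation of β-monosubstituted alkyl enones to peroxyhemiketals and the non-asymmetric addition of H2O2 to mesityl oxide giving 3,5,5-trimethyl-1,2-dioxolan-3-ol.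

**Step 6**
Reactants: 10 (5S)-3,5-dimethyl-5-[(7E,9E,12Z)-pentadeca-7,9,12-trien-1-yl]-1,2-dioxolan-3-ol
Product: 13 methyl 2-[(3R,5S)-3,5-dimethyl-5-[(7E,9E,12Z)-pentadeca-7,9,12-trien-1-yl]-1,2-dioxolan-3-yl]acetate, via silyl peroxyketal 11 (not isolated), via peroxycarbenium ion 12 (not isolated)
Conditions: confined BINOL-derived N-triflyl imidodiphosphorimidate (IDPi, 5 mol %), 1-(tert-butyldimethylsilyloxy)-1-methoxyethene (3 equiv), Et2O, −78 → −60 °C
Reagents that add atoms: 1-(tert-butyldimethylsilyloxy)-1-methoxyethene, C=C(OC)O[Si](C)(C)C(C)(C)C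
Why: Proposed new method: counter-anion-controlled Mukaiyama-type substitution at a tertiary cyclic peroxycarbenium ion. The silylium/IDPi pair first silylates the hemiketal OH to give 11 and then ionises it to 12, which stays paired with the confined chiral anion. The anion shields one face, so the ketene acetal attacks C3 cis to the C5 methyl and trans to the C15 chain, giving 3R; this is also the weakly preferred substrate face, so the case is matched. The ketene acetal is many orders of magnitude more nucleophilic than the diene, so the side chain does not compete. The closest known reaction types are achiral Lewis-acid substitution of 3-alkoxy-1,2-dioxolanes by silyl ketene acetals via peroxycarbenium ions and IDPi-catalysed enantioselective addition of silyl ketene acetals to cyclic aliphatic oxocarbenium ions.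

**Step 7**
Reactants: 13 methyl 2-[(3R,5S)-3,5-dimethyl-5-[(7E,9E,12Z)-pentadeca-7,9,12-trien-1-yl]-1,2-dioxolan-3-yl]acetate
Product: 14 2-[(3R,5S)-3,5-dimethyl-5-[(7E,9E,12Z)-pentadeca-7,9,12-trien-1-yl]-1,2-dioxolan-3-yl]acetic acid
Conditions: LiOH (3 equiv), THF/H2O 3:1, 0 °C → rt; then 1 M HCl to pH 3
Reagents that add atoms: lithium hydroxide, [Li+].[OH-]
Why: In this saponification (BAc2), attack at the unhindered ester carbonyl is faster than α-deprotonation, the fully substituted dialkyl peroxide has no α-H for base-induced cleavage, and the carboxylate once formed blocks retro-Michael opening, so C3 and C5 are untouched.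

**Compound list**
1 | (Z)-hex-3-en-1-ol | CC/C=C\CCO | starting material
2 | (Z)-hex-3-enal | CC/C=C\CC=O | intermediate
3 | (1E,4Z)-1-iodohepta-1,4-diene | CC/C=C\C/C=C/I | intermediate
4 | deca-1,9-diyne | C#CCCCCCCC#C | starting material
5 | chlorobis(cyclopentadienyl)[(1E)-dec-1-en-9-yn-1-yl]zirconium | C#CCCCCCC/C=C/[Zr](Cl)(C1C=CC=C1)C1C=CC=C1 | intermediate
6 | (9E,11E,14Z)-heptadeca-9,11,14-trien-1-yne | CC/C=C\C/C=C/C=C/CCCCCCC#C | intermediate
7 | dimethyl[(1E,9E,11E,14Z)-2-methylheptadeca-1,9,11,14-tetraen-1-yl]alane | CC/C=C\C/C=C/C=C/CCCCCC/C(C)=C/[Al](C)C | intermediate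
8 | (3E,11E,13E,16Z)-4-methylnonadeca-3,11,13,16-tetraen-2-one | CC/C=C\C/C=C/C=C/CCCCCC/C(C)=C/C(C)=O | intermediate
9 | (4S,11E,13E,16Z)-4-hydroperoxy-4-methylnonadeca-11,13,16-trien-2-one | CC/C=C\C/C=C/C=C/CCCCCC[C@@](OO)(C)CC(C)=O | intermediate
10 | (5S)-3,5-dimethyl-5-[(7E,9E,12Z)-pentadeca-7,9,12-trien-1-yl]-1,2-dioxolan-3-ol (C3 anomers) | CC/C=C\C/C=C/C=C/CCCCCC[C@@]1(C)CC(C)(O)OO1 | intermediate
11 | (5S)-3-(tert-butyldimethylsilyloxy)-3,5-dimethyl-5-[(7E,9E,12Z)-pentadeca-7,9,12-trien-1-yl]-1,2-dioxolane | CC/C=C\C/C=C/C=C/CCCCCC[C@@]1(C)CC(C)(O[Si](C)(C)C(C)(C)C)OO1 | intermediate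
12 | (5S)-3,5-dimethyl-5-[(7E,9E,12Z)-pentadeca-7,9,12-trien-1-yl]-4,5-dihydro-1,2-dioxol-2-ium (peroxycarbenium ion, IDPi counter-anion) | CC/C=C\C/C=C/C=C/CCCCCC[C@@]1(C)CC(C)=[O+]O1 | intermediate
13 | methyl 2-[(3R,5S)-3,5-dimethyl-5-[(7E,9E,12Z)-pentadeca-7,9,12-trien-1-yl]-1,2-dioxolan-3-yl]acetate | CC/C=C\C/C=C/C=C/CCCCCC[C@@]1(C)C[C@](C)(CC(=O)OC)OO1 | intermediate
14 | 2-[(3R,5S)-3,5-dimethyl-5-[(7E,9E,12Z)-pentadeca-7,9,12-trien-1-yl]-1,2-dioxolan-3-yl]acetic acid | CC/C=C\C/C=C/C=C/CCCCCC[C@@]1(C)C[C@](C)(CC(=O)O)OO1 | target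

**Total steps:** 7. **Longest linear sequence:** 7 (1 → 2 → 3 → 6 → 8 → 10 → 13 → 14).

**Three steps most likely to fail**

**Step 5 (new method).**
- Risks: the β,β-disubstituted iminium ion reacts slowly. E/Z scrambling through the dienamine would erode the methyl/chain discrimination. Reversible addition and epoxide formation compete.
- Fallback (known chemistry, resolution instead of asymmetric catalysis): it sets out from 8 and returns at 13. Treat 8 with 30 % H2O2 and catalytic NaOH in MeOH at 0 °C, the classical addition to mesityl-oxide-type enones. This gives the racemic 3,5-dimethyl-5-trienyl-1,2-dioxolan-3-ol F3. MeOH/PPTS converts it into the racemic 3-methoxy-1,2-dioxolane F4. TiCl4 and the same silyl ketene acetal in CH2Cl2 at −78 °C then give the racemic trans ester F5 next to the racemic cis ester F6, which is removed on silica. Preparative chiral SFC of F5 delivers 13.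

**Step 6 (new method).**
- Risks: the free hemiketal may open and react as a ketone. The chiral anion may not control a tertiary peroxycarbenium ion. Acid-induced O–O fragmentation is possible.
- Fallback (known chemistry, substrate control plus separation through a different electrophile): it sets out from 10 and returns at 13. Ketalise 10 with MeOH/PPTS to the (5S)-3-methoxy-1,2-dioxolane F7. Treat this with TiCl4 (1 equiv) and the silyl ketene acetal in CH2Cl2 at −78 °C. The reaction gives 13 together with its C3 epimer, the (3S,5S)-cis ester F8, in about 1–2:1. The two are separated by silica chromatography or HPLC.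

**Step 4.**
- Risks: methyl transfer may compete with alkenyl transfer in the acylation. AcCl with aluminium Lewis acids may attack the diene or the THF solvent.
- Fallback (polarity reversal, vinyl electrophile plus acyl-anion equivalent): it sets out from 7, generated from 6 as in step 4, and returns at 8. Quench 7 with I2 (THF, −30 °C, dark) to the (E)-vinyl iodide F1. Couple this with tributyl(1-ethoxyvinyl)stannane (Pd(PPh3)4, CuI, DMF, 60 °C, Stille) to the 2-ethoxydiene F2. Hydrolyse F2 with 1 M HCl/THF at rt to give 8 with the E geometry retained.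

**Further compounds**
F1 | step 4 | (1E,9E,11E,14Z)-1-iodo-2-methylheptadeca-1,9,11,14-tetraene | CC/C=C\C/C=C/C=C/CCCCCC/C(C)=C/I
F2 | step 4 | (3E,11E,13E,16Z)-2-ethoxy-4-methylnonadeca-1,3,11,13,16-pentaene | CC/C=C\C/C=C/C=C/CCCCCC/C(C)=C/C(=C)OCC
F3 | step 5 | racemic 3,5-dimethyl-5-[(7E,9E,12Z)-pentadeca-7,9,12-trien-1-yl]-1,2-dioxolan-3-ol | CC/C=C\C/C=C/C=C/CCCCCCC1(C)CC(C)(O)OO1
F4 | step 5 | racemic 3-methoxy-3,5-dimethyl-5-[(7E,9E,12Z)-pentadeca-7,9,12-trien-1-yl]-1,2-dioxolane | CC/C=C\C/C=C/C=C/CCCCCCC1(C)CC(C)(OC)OO1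
F5 | step 5 | racemic trans methyl ester, drawn as its (3S,5R) half (the other half is 13) | CC/C=C\C/C=C/C=C/CCCCCC[C@]1(C)C[C@@](C)(CC(=O)OC)OO1
F6 | step 5 | racemic cis methyl ester, drawn as its (3R,5R) half | CC/C=C\C/C=C/C=C/CCCCCC[C@]1(C)C[C@](C)(CC(=O)OC)OO1
F7 | step 6 | (5S)-3-methoxy-3,5-dimethyl-5-[(7E,9E,12Z)-pentadeca-7,9,12-trien-1-yl]-1,2-dioxolane | CC/C=C\C/C=C/C=C/CCCCCC[C@@]1(C)CC(C)(OC)OO1
F8 | step 6 | methyl 2-[(3S,5S)-3,5-dimethyl-5-[(7E,9E,12Z)-pentadeca-7,9,12-trien-1-yl]-1,2-dioxolan-3-yl]acetate | CC/C=C\C/C=C/C=C/CCCCCC[C@@]1(C)C[C@@](C)(CC(=O)OC)OO1
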